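A small charge of free catalyst, 1.0 mM, has to turn 2.0 M of substrate, and it destroys itself as it works.

    gas phase ⇌ dissolved gas, rate k1*(csat - [dissolved gas]) (k1 = 0.19 s⁻¹, csat = 130 mM)
    substrate + dissolved gas + free catalyst ⇌ free catalyst + product (K2 = 4.7 L mol⁻¹, k2 = 84 L² mol⁻² s⁻¹)
    2 free catalyst → spent catalyst (k3 = 8.7 L mol⁻¹ s⁻¹)

substrate 2.0 M; gas phase 130 mM (held); free catalyst 1.0 mM; time 2.0 min

- for a step with 2 of a species take k times the square, and two of it per event
- at the start none of the gas is dissolved
- run time (flask): 2.0 min

- amount of product at 2.0 min, in percent of the substrate charged
- concentration of dissolved gas in solution at 1.0 min, in percent of saturation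
- the change that raises the amount of product at 2.0 min, in percent of the substrate charged most ("none" if none brings more than 2 percentage points) (violet / grey / ochre / none)
- amount of product at 2.0 min, in percent of the substrate charged, after ochre

- violet: doubling the amount of free catalyst, all else as stated
- grey: doubling the transfer coefficient of step 1, all else as stated
- ochre: doubling the saturation concentration of gas phase, all else as stated

**Two flasks.** Beside this flask put a neighbour that looks nearly the same, with 0.0040 M of free catalyst, 4.00 times the charge. You may expect it to run well ahead, so let us reckon both by hand.

**The ceiling.** Dissolved gas refills with a time of 0.0877 min, shorter than the run, so freeze it in a quasi-steady state, uptake equal to use. Free catalyst stands on both sides of step 2, so it drops out of the balance. With the gas at saturation, c(product) stops at 37.9% of the substrate in both flasks.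

**The reach.** The first half-life of free catalyst by its own step is 0.958 min, shorter than the run, and 0.239 min in the neighbour. Averaged over the run, c(free catalyst) is 0.540 mM here and 1.07 mM there, a rise of 1.98 times, less than the charge rose. In my balance, which counts the forward use of step 2 and not its way back, the mean catalyst leaves a share 67.7% of saturation here, 51.4% there. Multiply the rate constant of step 2, saturation plus the inverse equilibrium constant, that share, mean catalyst and time. This gives the reach, the number of relaxation times the dying catalyst buys: 1.26 here, 1.90 there. Each unit of reach shrinks the gap to the ceiling by a factor e.

So I reckon 27.2% here and 32.3% in the neighbour. At 1.0 min the same balance gives 86.4%. Doubling the catalyst gives a mean of 0.787 mM, and the best change comes out as ochre, which lifts the ceiling itself and gives 45.4%.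

**The forecast.** It gives 27.1%, 84%, ochre and 46%, and says of that change: “it clearly beats more catalyst or faster transfer”.

**The result.** This flask gives 26.7% and 82.9%; ochre adds 19 percentage points and reaches 45.4%. Left until 20.0 min, this flask stands at 37.4%. Read back through the ceiling, 26.7% is a reach of 1.22 in this flask. The neighbour ends at 31.3% with 10.7% of its free catalyst left, a reach of 1.75.

Its constants are those of an exercise; no experiment stands behind them.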